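**Retrosynthetic overview**

1. The last disconnection cuts the two enol ester C(=O)–O bonds on the central quinone (ring B). This gives atromentin 11, used with its phenols masked as silyl ethers (13), and the (2Z,4S,5S)-4,5-epoxyhex-2-enoate unit 18.
2. The strategy rests on the two outer rings A and C: each is a benzene ring whose only substituents are the hydroxyl at C4' and, para to it at C1', carbon C2 or C5 of ring B. Cutting C1'–C2' and C5'–C6' turns C1'/C6' into an ethynyl group on the quinone and C2'–C5' into a 1-methoxy-3-silyloxybutadiene.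
3. Rings A and C are therefore closed together by a twofold Diels–Alder addition with loss of methanol on 2,5-diethynyl-3,6-dimethoxy-1,4-benzoquinone 6, giving 10.
4. Ring B is bought as 1,2,4,5-tetramethoxybenzene 1 and taken to 6 by bromination, twofold Sonogashira coupling, oxidative demethylation and desilylation.
5. Order of ring formation: ring B (purchased), then rings A and C (step 5). The two oxiranes are made separately from (E)-crotyl alcohol by Sharpless epoxidation (step 8) and attached in step 12.

Key step: step 5

Remark: (E)-crotyl alcohol 14 is taken free of the Z isomer, and the diethynylquinone 6 is carried into step 5 as a cold solution without storage.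

**Route**

Step 1
Reactants: 1 1,2,4,5-tetramethoxybenzene
Product: 2 1,4-dibromo-2,3,5,6-tetramethoxybenzene
Conditions: Br2 (2.2 equiv), CH2Cl2, 0 °C to rt
Reagents that add atoms: bromine, BrBr
Why: Electrophilic aromatic bromination, in which the only two ring C–H positions of 1 are each flanked by two methoxy groups and strongly activated, so twofold substitution can give only 2.

Step 2
Reactants: 2 1,4-dibromo-2,3,5,6-tetramethoxybenzene; 3 trimethylsilylacetylene (two molecules)
Product: 4 1,4-bis[(trimethylsilyl)ethynyl]-2,3,5,6-tetramethoxybenzene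
Conditions: 3 (3 equiv), PdCl2(PhCN)2 (5 mol %), [HP(t-Bu)3]BF4 (10 mol %), CuI (5 mol %), i-Pr2NH, 1,4-dioxane, 60 °C
Reagents that add atoms: none
Why: Twofold Sonogashira coupling, in which zerovalent palladium carrying the bulky, electron-rich P(t-Bu)3 inserts into each of the two hindered, electron-rich C–Br bonds and one molecule of the slim alkyne 3 is delivered as its copper acetylide at each position, so that two molecules of 3 are consumed per molecule of 2.

Step 3
Reactants: 4 1,4-bis[(trimethylsilyl)ethynyl]-2,3,5,6-tetramethoxybenzene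
Product: 5 2,5-dimethoxy-3,6-bis[(trimethylsilyl)ethynyl]-1,4-benzoquinone
Conditions: (NH4)2Ce(NO3)6 (2.5 equiv), MeCN/H2O, 0 °C
Reagents that add atoms: water, O
Why: Oxidative demethylation by tetravalent cerium, in which two one-electron oxidations and attack of water at a para pair of methoxy-bearing carbons expel two molecules of methanol to give the para-quinone; both para pairs lead to the same compound 5 and the silylalkynes are inert to the oxidant.

Step 4
Reactants: 5 2,5-dimethoxy-3,6-bis[(trimethylsilyl)ethynyl]-1,4-benzoquinone
Product: 6 2,5-diethynyl-3,6-dimethoxy-1,4-benzoquinone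
Conditions: AgNO3 (20 mol %), acetone/H2O/CH2Cl2, rt, dark
Reagents that add atoms: none
Why: Silver-catalysed protodesilylation, in which AgNO3 activates the C(sp)–Si bond towards attack of water at silicon through a silver acetylide that is protonated in the wet medium, freeing both terminal alkynes under neutral conditions that spare the base-sensitive methoxyquinone.

Step 5
Reactants: 6 2,5-diethynyl-3,6-dimethoxy-1,4-benzoquinone; 7 (E)-1-methoxy-3-(trimethylsilyloxy)buta-1,3-diene (two molecules)
Product: 10 2,5-bis(4-hydroxyphenyl)-3,6-dimethoxy-1,4-benzoquinone, via bis-cyclohexadiene cycloadduct 8 (not isolated), via bis(trimethylsilyl) aryl ether 9 (not isolated)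
Conditions: 7 (4 equiv), toluene, 70 °C, Ar, dark; then 0.5 M HCl, THF, rt
Reagents that add atoms: none
Why: Proposed new method: the unsubstituted CH2 terminus of the diene, its most nucleophilic carbon, attacks the terminal alkyne carbon, which is the δ-carbon of the ynenone C≡C–C=C–C=O that runs through the ring alkene to a quinone carbonyl, while the methoxy-bearing terminus bonds to the internal alkyne carbon in a concerted, asynchronous normal-demand [4+2] cycloaddition to give the 1,4-cyclohexadiene 8; 1,4-loss of methanol then aromatises each new ring to the aryl silyl ether 9 and dilute acid frees the phenols. The closest known reaction type is the Diels–Alder benzannulation of 1-methoxy-3-silyloxybutadienes with propiolates and ynones to 4-hydroxybenzoates and 4-hydroxyaryl ketones, whereas an ethynylquinone has not served as the 2π partner. Each of the two benzene rings closes by an intermolecular [4+2] cycloaddition that forms two C–C bonds (four in all), followed by eliminative aromatisation. The methoxy-bearing sp3 carbons of 8 are transient stereocentres erased on aromatisation, so 10 has no stereocentre and no stereocontrol is called for. The step needs para regiochemistry, which the matched polarisation of diene and ynenone should secure, and reaction at the alkynes and not at the C=C or C=O bonds of the quinone, which should follow because both ring alkenes are tetrasubstituted and carry donor methoxy groups and because no Lewis acid is present to activate the carbonyls.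

Step 6
Reactants: 10 2,5-bis(4-hydroxyphenyl)-3,6-dimethoxy-1,4-benzoquinone
Product: 11 2,5-dihydroxy-3,6-bis(4-hydroxyphenyl)-1,4-benzoquinone (atromentin)
Conditions: 2 M NaOH (aq.), 1,4-dioxane, 50 °C, Ar; then 2 M HCl to pH 2
Reagents that add atoms: sodium hydroxide, [Na+].[OH-]
Why: Addition–elimination at the two vinylogous methyl ester carbons, in which hydroxide adds to C3 and C6 of the quinone and expels methoxide to give the stabilised vinylogous carboxylate while the phenoxides are spectators, and acidification precipitates 11.

Step 7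
Reactants: 11 2,5-dihydroxy-3,6-bis(4-hydroxyphenyl)-1,4-benzoquinone
Product: 13 2,5-bis[4-(tert-butyldimethylsilyloxy)phenyl]-3,6-dihydroxy-1,4-benzoquinone, via tetrakis-silyl ether 12 (not isolated)
Conditions: TBSCl (5 equiv), imidazole, DMF, rt; then AcOH/THF/H2O, rt
Reagents that add atoms: tert-butyldimethylsilyl chloride, CC(C)(C)[Si](C)(C)Cl
Why: Silylation with TBSCl and imidazole (Corey conditions) caps all four hydroxyls, and because the two silyl groups on the quinone oxygens are vinylogous silyl esters they are hydrolysed by aqueous acetic acid while the aryl silyl ethers stay in place.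

Step 8
Reactants: 14 (E)-but-2-en-1-ol
Product: 15 [(2S,3S)-3-methyloxiran-2-yl]methanol
Conditions: Ti(Oi-Pr)4 (10 mol %), L-(+)-diisopropyl tartrate (12 mol %), t-BuOOH, 4 Å molecular sieves, CH2Cl2, −20 °C
Reagents that add atoms: tert-butyl hydroperoxide, CC(C)(C)OO
Why: Sharpless asymmetric epoxidation, in which the titanium–L-(+)-tartrate complex delivers the peroxide oxygen to one face of the E allylic alcohol and so sets C2 and C3 as S,S, the trans relationship following from stereospecific syn addition to the E alkene.

Step 9
Reactants: 15 [(2S,3S)-3-methyloxiran-2-yl]methanol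
Product: 16 (2R,3S)-3-methyloxirane-2-carbaldehyde (kept as a cold concentrated solution and used at once)
Conditions: Dess–Martin periodinane, pyridine, CH2Cl2, 0 °C to rt
Reagents that add atoms: none
Why: Dess–Martin oxidation of the primary alcohol stops at the aldehyde under buffered, non-aqueous conditions, and the oxirane carbon next to the carbonyl does not epimerise because enolisation would place a double bond on the three-membered ring (the descriptor at C2 changes from S to R only through the priority rules).

Step 10
Reactants: 16 (2R,3S)-3-methyloxirane-2-carbaldehyde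
Product: 17 methyl (2Z)-3-[(2S,3S)-3-methyloxiran-2-yl]prop-2-enoate
Conditions: (CF3CH2O)2P(O)CH2CO2Me, KN(SiMe3)2, 18-crown-6, THF, −78 °C
Reagents that add atoms: methyl 2-[bis(2,2,2-trifluoroethoxy)phosphoryl]acetate, COC(=O)CP(=O)(OCC(F)(F)F)OCC(F)(F)F
Why: Still–Gennari variant of the Horner–Wadsworth–Emmons olefination, in which the bis(trifluoroethyl) phosphonate and a dissociated potassium counter-ion make the first adduct eliminate faster than it equilibrates, giving the Z enoate under kinetic control without touching the two stereocentres.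

Step 11
Reactants: 17 methyl (2Z)-3-[(2S,3S)-3-methyloxiran-2-yl]prop-2-enoate
Product: 18 potassium (2Z)-3-[(2S,3S)-3-methyloxiran-2-yl]prop-2-enoate
Conditions: KOSiMe3 (1.05 equiv), Et2O, rt; filtration
Reagents that add atoms: potassium trimethylsilanolate, C[Si](C)(C)[O-].[K+]
Why: Anhydrous ester cleavage with potassium trimethylsilanolate gives the potassium carboxylate directly as a precipitate, so the free Z acid, which could lactonise by opening its own oxirane, is never formed.

Step 12
Reactants: 18 potassium (2Z)-3-[(2S,3S)-3-methyloxiran-2-yl]prop-2-enoate (two molecules); 13 2,5-bis[4-(tert-butyldimethylsilyloxy)phenyl]-3,6-dihydroxy-1,4-benzoquinone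
Product: 20 2,5-bis[4-(tert-butyldimethylsilyloxy)phenyl]-3,6-dioxocyclohexa-1,4-diene-1,4-diyl bis{(2Z)-3-[(2S,3S)-3-methyloxiran-2-yl]prop-2-enoate}, via mixed anhydride 19 (not isolated)
Conditions: 18 (2.6 equiv), 2,4,6-Cl3C6H2COCl (2.5 equiv), THF, 0 °C; then 13, Et3N, DMAP (20 mol %), toluene, 0 °C to rt
Reagents that add atoms: none
Why: Yamaguchi esterification, in which the carboxylate forms a mixed anhydride with the hindered aroyl chloride, DMAP transfers the unhindered enoyl group, and the two acidic, chelated quinone hydroxyls, present as ammonium enolates, are acylated on oxygen just as a carboxylate is in anhydride formation, the phenols being masked.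

Step 13
Reactants: 20 2,5-bis[4-(tert-butyldimethylsilyloxy)phenyl]-3,6-dioxocyclohexa-1,4-diene-1,4-diyl bis{(2Z)-3-[(2S,3S)-3-methyloxiran-2-yl]prop-2-enoate}
Product: 21 2,5-bis(4-hydroxyphenyl)-3,6-dioxocyclohexa-1,4-diene-1,4-diyl bis{(2Z)-3-[(2S,3S)-3-methyloxiran-2-yl]prop-2-enoate} (CNP0407724.1)
Conditions: Bu4NF (2.4 equiv), AcOH (3 equiv), THF, 0 °C
Reagents that add atoms: none
Why: Fluoride-induced cleavage of the two aryl silyl ethers, with acetic acid present to protonate each phenoxide at once so that the enol esters, the oxiranes and the Z alkenes are not attacked.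

**Compound list**

1 | 1,2,4,5-tetramethoxybenzene | COc1cc(OC)c(OC)cc1OC | starting material
2 | 1,4-dibromo-2,3,5,6-tetramethoxybenzene | COc1c(Br)c(OC)c(OC)c(Br)c1OC | intermediate
3 | trimethylsilylacetylene | C#C[Si](C)(C)C | starting material
4 | 1,4-bis[(trimethylsilyl)ethynyl]-2,3,5,6-tetramethoxybenzene | COc1c(C#C[Si](C)(C)C)c(OC)c(OC)c(C#C[Si](C)(C)C)c1OC | intermediate
5 | 2,5-dimethoxy-3,6-bis[(trimethylsilyl)ethynyl]-1,4-benzoquinone | COC1=C(C#C[Si](C)(C)C)C(=O)C(OC)=C(C#C[Si](C)(C)C)C1=O | intermediate
6 | 2,5-diethynyl-3,6-dimethoxy-1,4-benzoquinone | C#CC1=C(OC)C(=O)C(C#C)=C(OC)C1=O | intermediate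
7 | (E)-1-methoxy-3-(trimethylsilyloxy)buta-1,3-diene | CO/C=C/C(=C)O[Si](C)(C)C | starting material
8 | 2,5-bis[6-methoxy-4-(trimethylsilyloxy)cyclohexa-1,4-dien-1-yl]-3,6-dimethoxy-1,4-benzoquinone (mixture of diastereomers) | COC1=C(C2=CCC(O[Si](C)(C)C)=CC2OC)C(=O)C(OC)=C(C2=CCC(O[Si](C)(C)C)=CC2OC)C1=O | intermediate
9 | 2,5-dimethoxy-3,6-bis[4-(trimethylsilyloxy)phenyl]-1,4-benzoquinone | COC1=C(c2ccc(O[Si](C)(C)C)cc2)C(=O)C(OC)=C(c2ccc(O[Si](C)(C)C)cc2)C1=O | intermediate
10 | 2,5-bis(4-hydroxyphenyl)-3,6-dimethoxy-1,4-benzoquinone | COC1=C(c2ccc(O)cc2)C(=O)C(OC)=C(c2ccc(O)cc2)C1=O | intermediate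
11 | 2,5-dihydroxy-3,6-bis(4-hydroxyphenyl)-1,4-benzoquinone (atromentin) | OC1=C(c2ccc(O)cc2)C(=O)C(O)=C(c2ccc(O)cc2)C1=O | intermediate
12 | 2,5-bis(tert-butyldimethylsilyloxy)-3,6-bis[4-(tert-butyldimethylsilyloxy)phenyl]-1,4-benzoquinone | CC(C)(C)[Si](C)(C)OC1=C(c2ccc(O[Si](C)(C)C(C)(C)C)cc2)C(=O)C(O[Si](C)(C)C(C)(C)C)=C(c2ccc(O[Si](C)(C)C(C)(C)C)cc2)C1=O | intermediate
13 | 2,5-bis[4-(tert-butyldimethylsilyloxy)phenyl]-3,6-dihydroxy-1,4-benzoquinone | OC1=C(c2ccc(O[Si](C)(C)C(C)(C)C)cc2)C(=O)C(O)=C(c2ccc(O[Si](C)(C)C(C)(C)C)cc2)C1=O | intermediate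
14 | (E)-but-2-en-1-ol (crotyl alcohol) | C/C=C/CO | starting material
15 | [(2S,3S)-3-methyloxiran-2-yl]methanol | C[C@@H]1O[C@H]1CO | intermediate
16 | (2R,3S)-3-methyloxirane-2-carbaldehyde | C[C@@H]1O[C@H]1C=O | intermediate
17 | methyl (2Z)-3-[(2S,3S)-3-methyloxiran-2-yl]prop-2-enoate | C[C@@H]1O[C@H]1/C=C\C(=O)OC | intermediate
18 | potassium (2Z)-3-[(2S,3S)-3-methyloxiran-2-yl]prop-2-enoate | C[C@@H]1O[C@H]1/C=C\C(=O)[O-].[K+] | intermediate
19 | (2Z)-3-[(2S,3S)-3-methyloxiran-2-yl]prop-2-enoic 2,4,6-trichlorobenzoic anhydride | C[C@@H]1O[C@H]1/C=C\C(=O)OC(=O)c1c(Cl)cc(Cl)cc1Cl | intermediate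
20 | 2,5-bis[4-(tert-butyldimethylsilyloxy)phenyl]-3,6-dioxocyclohexa-1,4-diene-1,4-diyl bis{(2Z)-3-[(2S,3S)-3-methyloxiran-2-yl]prop-2-enoate} | C[C@@H]1O[C@H]1/C=C\C(=O)OC1=C(c2ccc(O[Si](C)(C)C(C)(C)C)cc2)C(=O)C(OC(=O)/C=C\[C@@H]2O[C@H]2C)=C(c2ccc(O[Si](C)(C)C(C)(C)C)cc2)C1=O | intermediate
21 | 2,5-bis(4-hydroxyphenyl)-3,6-dioxocyclohexa-1,4-diene-1,4-diyl bis{(2Z)-3-[(2S,3S)-3-methyloxiran-2-yl]prop-2-enoate} | C[C@@H]1O[C@H]1/C=C\C(=O)OC1=C(c2ccc(O)cc2)C(=O)C(OC(=O)/C=C\[C@@H]2O[C@H]2C)=C(c2ccc(O)cc2)C1=O | target

**Step count**

Total: 13 steps. Longest linear sequence: 9 steps (steps 1–7, 12 and 13, from 1); the side chain takes steps 8–11 before it joins in step 12.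

**Steps most likely to fail**

Step 5 (Proposed new method). The electron-rich diene may transfer an electron to the quinone, or add to the ring alkenes or carbonyls of the quinone instead of the alkynes. The diethynylquinone may also polymerise before both alkynes have reacted, or the second cycloaddition may stall after the first. The fallback uses known chemistry and sets out from compound 2. Oxidative demethylation with (NH4)2Ce(NO3)6 in MeCN/H2O should give 2,5-dibromo-3,6-dimethoxy-1,4-benzoquinone F1. Twofold Suzuki–Miyaura coupling of F1 with 4-(tert-butyldimethylsilyloxy)phenylboronic acid (Pd(PPh3)4, K3PO4, 1,4-dioxane, 90 °C) should give 2,5-bis[4-(tert-butyldimethylsilyloxy)phenyl]-3,6-dimethoxy-1,4-benzoquinone F2. Aqueous NaOH in dioxane followed by acidification then cleaves both aryl silyl ethers and both vinylogous methyl esters, and the route is rejoined at compound 11. Partial loss of the silyl groups during the coupling does no harm, since they are removed in the next operation anyway.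

Step 12. The activated Z-enoyl species may isomerise to the E isomer through reversible conjugate addition of DMAP. The oxirane may be opened by chloride or by the neighbouring acyl group while the acid is activated. The weakly nucleophilic, chelated enolate may be acylated only once. The fallback reverses the polarity of the bond formation and sets out from compound 13. Oxalyl chloride with catalytic DMF in CH2Cl2 should convert the two vinylogous acid hydroxyls into the vinylogous acid chloride 2,5-dichloro-3,6-bis[4-(tert-butyldimethylsilyloxy)phenyl]-1,4-benzoquinone F3. The unactivated carboxylate 18 (18-crown-6, MeCN, rt) then replaces both chlorides by addition–elimination, the way oxygen nucleophiles substitute haloquinones. The route is rejoined at compound 20, and the Z-enoyl group is never turned into an acylating agent.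

Step 13. Fluoride or a liberated phenoxide may attack the enol esters, which are vinylogous anhydrides, so that acyl groups are lost or migrate to the phenols. Fluoride may also open the vinyl oxiranes. The fallback leaves out the phenol protection and sets out from compound 11. The mixed anhydride 19 is made from 18 as in step 12 and added to 11 with i-Pr2NEt (2 equiv) in DMF/THF at −20 °C without DMAP. Only the two strongly acidic quinone hydroxyls are deprotonated and acylated, while the far less acidic phenols stay neutral, and the target 21 is reached directly. This fallback makes no compound outside the compound list (F0).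

**Further compounds**

F1 | step 5 | 2,5-dibromo-3,6-dimethoxy-1,4-benzoquinone | COC1=C(Br)C(=O)C(OC)=C(Br)C1=O
F2 | step 5 | 2,5-bis[4-(tert-butyldimethylsilyloxy)phenyl]-3,6-dimethoxy-1,4-benzoquinone | COC1=C(c2ccc(O[Si](C)(C)C(C)(C)C)cc2)C(=O)C(OC)=C(c2ccc(O[Si](C)(C)C(C)(C)C)cc2)C1=O
F3 | step 12 | 2,5-dichloro-3,6-bis[4-(tert-butyldimethylsilyloxy)phenyl]-1,4-benzoquinone | ClC1=C(c2ccc(O[Si](C)(C)C(C)(C)C)cc2)C(=O)C(Cl)=C(c2ccc(O[Si](C)(C)C(C)(C)C)cc2)C1=O
F0 | step 13 | none | none
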